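The carbonyl carbon C9 of the γ-butyrolactone ring is flanked only by the ring oxygen and C8, and the route exploits this: both bonds to C9 are cut and C9 becomes carbon monoxide. (Labels: C9 carbonyl, C8 α-carbon, C7 its benzylic CH2, C8′ β-carbon, C9′ ring OCH2, C7′ carbinol carbon.) In one operation a palladium-catalysed cyclocarbonylation joins the C9′ hydroxyl, CO and an aryl alkyne (C8≡C7), closing the five-membered ring as its (E)-arylidene lactone. The precursor is an anti homopropargylic alcohol with C8′ and C7′ already set by an allenylzinc addition to veratraldehyde; its C7′ hydroxyl is silylated and its phenol is a TIPS ether. Reduction, equilibration at C8 and desilylation finish the route.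

Key step: step 11

Remarks on the chemistry
- The target is (8R,8′R,7′S), trans across C8–C8′. In the zigzag Ar–C7′–C8′–C8 the C7′ oxygen and C9′ are anti. Precursor 16 and lactone 18 carry the same C8′ and C7′ configuration as the target.
- The C7′ hydroxyl is also 1,4 to C8 and would compete for lactonisation, so it stays a TBS ether through the key step. The C9′ oxygen travels as a primary TBS ether that is removed selectively just before.
- Assumption: in step 6 the alkynyl group takes the site an aryl group takes in aryl ketone reductions, so the (R,R) catalyst is expected to give the (S) carbinol; if the sense were opposite, the (S,S) catalyst would be used.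

Step 1
Reactants: 1 vanillin
Product: 2 3-methoxy-4-(triisopropylsilyloxy)benzaldehyde
Conditions: TIPSCl, imidazole, DMF, rt
Reagents that add atoms: triisopropylsilyl chloride, CC(C)[Si](Cl)(C(C)C)C(C)C
Why: Imidazole-promoted O-silylation of a phenol; the hindered aryl TIPS ether should withstand n-BuLi, Et2Zn and HF·pyridine later.

Step 2
Reactants: 2 3-methoxy-4-(triisopropylsilyloxy)benzaldehyde
Product: 3 4-(2,2-dibromovinyl)-2-methoxy-1-(triisopropylsilyloxy)benzene
Conditions: CBr4, PPh3, CH2Cl2, 0 °C
Reagents that add atoms: carbon tetrabromide, BrC(Br)(Br)Br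
Why: Ramirez dibromo-olefination (first stage of the Corey–Fuchs reaction), a Wittig reaction of the ylide Ph3P=CBr2 formed in the flask with an aromatic aldehyde.

Step 3
Reactants: 4 methyl glycolate
Product: 5 methyl (tert-butyldimethylsilyloxy)acetate
Conditions: TBSCl, imidazole, CH2Cl2, rt
Reagents that add atoms: tert-butyldimethylsilyl chloride, CC(C)(C)[Si](C)(C)Cl
Why: Standard imidazole-promoted silylation of a primary alcohol.

Step 4
Reactants: 5 methyl (tert-butyldimethylsilyloxy)acetate
Product: 6 2-(tert-butyldimethylsilyloxy)-N-methoxy-N-methylacetamide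
Conditions: MeNH(OMe)·HCl, i-PrMgCl, THF, −20 → 0 °C
Reagents that add atoms: N,O-dimethylhydroxylamine hydrochloride, CNOC.Cl
Why: Weinreb amide formation by aminolysis of the ester with the chloromagnesium amide made in the flask.

Step 5
Reactants: 3 4-(2,2-dibromovinyl)-2-methoxy-1-(triisopropylsilyloxy)benzene; 6 2-(tert-butyldimethylsilyloxy)-N-methoxy-N-methylacetamide
Product: 9 1-(tert-butyldimethylsilyloxy)-4-[3-methoxy-4-(triisopropylsilyloxy)phenyl]but-3-yn-2-one, via lithium arylacetylide 7 (not isolated), via tetrahedral lithium hemiaminal adduct 8 (not isolated)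
Conditions: n-BuLi (2.1 equiv), THF, −78 °C; then 6, −78 → 0 °C; aq NH4Cl
Reagents that add atoms: none
Why: Second stage of the Corey–Fuchs reaction gives lithium acetylide 7, which is trapped in a Weinreb ketone synthesis; chelated adduct 8 should persist until the quench and so prevent over-addition.

Step 6
Reactants: 9 1-(tert-butyldimethylsilyloxy)-4-[3-methoxy-4-(triisopropylsilyloxy)phenyl]but-3-yn-2-one
Product: 10 (S)-1-(tert-butyldimethylsilyloxy)-4-[3-methoxy-4-(triisopropylsilyloxy)phenyl]but-3-yn-2-ol
Conditions: Ru[(R,R)-TsNCH(Ph)CH(Ph)NH](p-cymene) (1 mol%), i-PrOH, rt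
Reagents that add atoms: none
Why: Noyori asymmetric transfer hydrogenation of an alkynyl ketone; the Ru–H/N–H pair of the (R,R) complex should deliver hydride to the carbonyl face that puts the alkynyl group in the aryl site, setting the carbinol carbon (the later C8′) as S.

Step 7
Reactants: 10 (S)-1-(tert-butyldimethylsilyloxy)-4-[3-methoxy-4-(triisopropylsilyloxy)phenyl]but-3-yn-2-ol
Product: 11 (S)-1-(tert-butyldimethylsilyloxy)-4-[3-methoxy-4-(triisopropylsilyloxy)phenyl]but-3-yn-2-yl methanesulfonate
Conditions: MsCl, Et3N, CH2Cl2, −78 → −40 °C; used without purification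
Reagents that add atoms: methanesulfonyl chloride, CS(=O)(=O)Cl
Why: O-Sulfonylation leaves the C–O stereocentre untouched, and the β-silyloxy group should retard ionisation of the propargylic mesylate if it is kept cold.

Step 8
Reactants: 11 (S)-1-(tert-butyldimethylsilyloxy)-4-[3-methoxy-4-(triisopropylsilyloxy)phenyl]but-3-yn-2-yl methanesulfonate; 12 veratraldehyde
Product: 14 (1S,2R)-2-[(tert-butyldimethylsilyloxy)methyl]-1-(3,4-dimethoxyphenyl)-4-[3-methoxy-4-(triisopropylsilyloxy)phenyl]but-3-yn-1-ol, via allenyl(ethyl)zinc reagent 13 (not isolated)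
Conditions: Pd(OAc)2 (5 mol%), PPh3 (5 mol%), Et2Zn (3 equiv), THF, −78 → −20 °C; aq NH4Cl
Reagents that add atoms: none
Why: Marshall propargylation (palladium/diethylzinc umpolung): zerovalent palladium should displace the mesylate anti-SN2′, transmetalation with retention gives allenylzinc 13, and its cyclic SE2′ addition to 12 on the zinc-bearing face inverts C8′ overall (S mesylate to 8′R), while the six-membered transition state that keeps the aldehyde aryl group away from the CH2OTBS branch gives the anti relationship and hence 7′S.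

Step 9
Reactants: 14 (1S,2R)-2-[(tert-butyldimethylsilyloxy)methyl]-1-(3,4-dimethoxyphenyl)-4-[3-methoxy-4-(triisopropylsilyloxy)phenyl]but-3-yn-1-ol
Product: 15 bis-TBS ether of 14 (C7′–OTBS and C9′–OTBS; 7′S,8′R)
Conditions: TBSOTf, 2,6-lutidine, CH2Cl2, −78 → 0 °C
Reagents that add atoms: tert-butyldimethylsilyl trifluoromethanesulfonate, CC(C)(C)[Si](C)(C)OS(=O)(=O)C(F)(F)F
Why: Silyl triflate with a hindered pyridine base is the standard silylation of a hindered secondary benzylic alcohol and touches no stereocentre.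

Step 10
Reactants: 15 bis-TBS ether of 14
Product: 16 (2R,3S)-3-(tert-butyldimethylsilyloxy)-3-(3,4-dimethoxyphenyl)-2-{[3-methoxy-4-(triisopropylsilyloxy)phenyl]ethynyl}propan-1-ol
Conditions: HF·pyridine, pyridine, THF, 0 °C
Reagents that add atoms: none
Why: Selective desilylation: buffered HF·pyridine should cleave the unhindered primary TBS ether well before the hindered secondary benzylic TBS ether or the aryl TIPS ether.

Step 11
Reactants: 16 (2R,3S)-3-(tert-butyldimethylsilyloxy)-3-(3,4-dimethoxyphenyl)-2-{[3-methoxy-4-(triisopropylsilyloxy)phenyl]ethynyl}propan-1-ol; 17 carbon monoxide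
Product: 18 (3E,4R)-4-[(S)-(tert-butyldimethylsilyloxy)(3,4-dimethoxyphenyl)methyl]-3-[3-methoxy-4-(triisopropylsilyloxy)benzylidene]oxolan-2-one
Conditions: Pd(OAc)2 (5 mol%), 2-PyPPh2 (20 mol%), TsOH·H2O (10 mol%), CO (20 bar), toluene, 70 °C
Reagents that add atoms: none
Why: Under CO, the cationic divalent palladium formed from Pd(OAc)2, the pyridylphosphine and the sulfonic acid should take up the C9′ hydroxyl and CO as a catalytic alkoxycarbonylpalladium species, which adds syn across the tethered alkyne with the acyl carbon C9 going to C8 and palladium to C7; protonolysis of the alkenyl–palladium bond with retention then releases 18 and returns divalent palladium. The closest known reaction type is the palladium-catalysed cyclocarbonylation (intramolecular hydroalkoxycarbonylation) of homopropargylic alcohols to α-alkylidene-γ-butyrolactones. The one ring closes in 5-exo-dig mode, C8 becoming a ring atom and C7 staying exocyclic, because a 6-endo closure after syn addition would need a trans double bond inside the ring. No stereocentre is created: C8′ and C7′ come from step 8 untouched, and the syn addition fixes the (E) geometry with the C7 hydrogen cis to the carbonyl. The selectivity needed is acyl delivery to C8 ahead of direct hydroxyl attack on the alkyne or a hydride pathway, and it is secured by the 1,4 spacing of the oxygen and C8, by CO pressure and by the silyl cap on the competing C7′ hydroxyl; the excess pyridylphosphine buffers the acid so that the benzylic silyl ether should survive.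

Step 12
Reactants: 18 (3E,4R)-arylidene lactone
Product: 19 (4R)-4-[(S)-(tert-butyldimethylsilyloxy)(3,4-dimethoxyphenyl)methyl]-3-[3-methoxy-4-(triisopropylsilyloxy)benzyl]oxolan-2-one (mixture of C8 epimers, cis expected to predominate)
Conditions: NaBH4, NiCl2·6H2O (20 mol%), MeOH/THF, 0 °C
Reagents that add atoms: none
Why: Nickel boride conjugate reduction of a cinnamate-type enoate, chemoselective over the lactone carbonyl and the benzylic C–O bond; C8 needs no control here because both epimers converge in step 13.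

Step 13
Reactants: 19 C8-epimeric lactone mixture
Product: 20 (3R,4R)-4-[(S)-(tert-butyldimethylsilyloxy)(3,4-dimethoxyphenyl)methyl]-3-[3-methoxy-4-(triisopropylsilyloxy)benzyl]oxolan-2-one
Conditions: DBU, toluene, 60 °C
Reagents that add atoms: none
Why: Base-mediated epimerisation through the lactone enolate places the C8 benzyl group trans to the bulky C8′ substituent under thermodynamic control (8R); C8′ and C7′ carry no acidic hydrogen and there is no β-leaving group.

Step 14
Reactants: 20 (3R,4R) bis-silyl trans lactone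
Product: 21 (3R,4R)-4-[(S)-(3,4-dimethoxyphenyl)(hydroxy)methyl]-3-(4-hydroxy-3-methoxybenzyl)oxolan-2-one (target)
Conditions: TBAF, AcOH (1:1), THF, 0 °C → rt
Reagents that add atoms: none
Why: Fluoride desilylation of the aryl TIPS and alkyl TBS ethers; the acetic acid buffer keeps the freed C7′ oxygen protonated, which should suppress acyl migration to the isomeric lactone, and avoids acid strong enough to ionise the electron-rich benzylic carbinol.

Compound list
1 | vanillin | COc1cc(C=O)ccc1O | starting material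
2 | 3-methoxy-4-(triisopropylsilyloxy)benzaldehyde | COc1cc(C=O)ccc1O[Si](C(C)C)(C(C)C)C(C)C | intermediate
3 | 4-(2,2-dibromovinyl)-2-methoxy-1-(triisopropylsilyloxy)benzene | COc1cc(C=C(Br)Br)ccc1O[Si](C(C)C)(C(C)C)C(C)C | intermediate
4 | methyl glycolate | COC(=O)CO | starting material
5 | methyl (tert-butyldimethylsilyloxy)acetate | COC(=O)CO[Si](C)(C)C(C)(C)C | intermediate
6 | 2-(tert-butyldimethylsilyloxy)-N-methoxy-N-methylacetamide | CON(C)C(=O)CO[Si](C)(C)C(C)(C)C | intermediate
7 | lithium [3-methoxy-4-(triisopropylsilyloxy)phenyl]acetylide | [Li]C#Cc1ccc(O[Si](C(C)C)(C(C)C)C(C)C)c(OC)c1 | intermediate (not isolated)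
8 | tetrahedral lithium hemiaminal adduct of 7 and 6 (racemic at the new carbon) | [Li]OC(C#Cc1ccc(O[Si](C(C)C)(C(C)C)C(C)C)c(OC)c1)(CO[Si](C)(C)C(C)(C)C)N(C)OC | intermediate (not isolated)
9 | 1-(tert-butyldimethylsilyloxy)-4-[3-methoxy-4-(triisopropylsilyloxy)phenyl]but-3-yn-2-one | COc1cc(C#CC(=O)CO[Si](C)(C)C(C)(C)C)ccc1O[Si](C(C)C)(C(C)C)C(C)C | intermediate
10 | (S)-1-(tert-butyldimethylsilyloxy)-4-[3-methoxy-4-(triisopropylsilyloxy)phenyl]but-3-yn-2-ol | COc1cc(C#C[C@H](O)CO[Si](C)(C)C(C)(C)C)ccc1O[Si](C(C)C)(C(C)C)C(C)C | intermediate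
11 | (S)-mesylate of 10 | COc1cc(C#C[C@H](OS(C)(=O)=O)CO[Si](C)(C)C(C)(C)C)ccc1O[Si](C(C)C)(C(C)C)C(C)C | intermediate
12 | veratraldehyde | COc1ccc(C=O)cc1OC | starting material
13 | (P)-allenyl(ethyl)zinc reagent, zinc and aryl on C7, H and CH2OTBS on C8′ | CC[Zn]C(c1ccc(O[Si](C(C)C)(C(C)C)C(C)C)c(OC)c1)=[C@@]=C([H])CO[Si](C)(C)C(C)(C)C | intermediate (not isolated)
14 | (1S,2R)-2-[(tert-butyldimethylsilyloxy)methyl]-1-(3,4-dimethoxyphenyl)-4-[3-methoxy-4-(triisopropylsilyloxy)phenyl]but-3-yn-1-ol | CC(C)(C)[Si](C)(C)OC[C@@H](C#Cc1ccc(O[Si](C(C)C)(C(C)C)C(C)C)c(OC)c1)[C@H](O)c1ccc(OC)c(OC)c1 | intermediate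
15 | bis-TBS ether of 14 (7′S,8′R) | CC(C)(C)[Si](C)(C)OC[C@@H](C#Cc1ccc(O[Si](C(C)C)(C(C)C)C(C)C)c(OC)c1)[C@H](O[Si](C)(C)C(C)(C)C)c1ccc(OC)c(OC)c1 | intermediate
16 | (2R,3S)-3-(tert-butyldimethylsilyloxy)-3-(3,4-dimethoxyphenyl)-2-{[3-methoxy-4-(triisopropylsilyloxy)phenyl]ethynyl}propan-1-ol | OC[C@@H](C#Cc1ccc(O[Si](C(C)C)(C(C)C)C(C)C)c(OC)c1)[C@H](O[Si](C)(C)C(C)(C)C)c1ccc(OC)c(OC)c1 | intermediate (key-step precursor)
17 | carbon monoxide | [C-]#[O+] | starting material
18 | (3E,4R)-4-[(S)-(tert-butyldimethylsilyloxy)(3,4-dimethoxyphenyl)methyl]-3-[3-methoxy-4-(triisopropylsilyloxy)benzylidene]oxolan-2-one | O=C1OC[C@H]([C@H](O[Si](C)(C)C(C)(C)C)c2ccc(OC)c(OC)c2)/C1=C\c1ccc(O[Si](C(C)C)(C(C)C)C(C)C)c(OC)c1 | intermediate (key-step product)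
19 | (4R)-4-[(S)-(tert-butyldimethylsilyloxy)(3,4-dimethoxyphenyl)methyl]-3-[3-methoxy-4-(triisopropylsilyloxy)benzyl]oxolan-2-one, C8 epimers (C8 left undefined) | O=C1OC[C@H]([C@H](O[Si](C)(C)C(C)(C)C)c2ccc(OC)c(OC)c2)C1Cc1ccc(O[Si](C(C)C)(C(C)C)C(C)C)c(OC)c1 | intermediate
20 | (3R,4R)-4-[(S)-(tert-butyldimethylsilyloxy)(3,4-dimethoxyphenyl)methyl]-3-[3-methoxy-4-(triisopropylsilyloxy)benzyl]oxolan-2-one | COc1cc(C[C@H]2C(=O)OC[C@@H]2[C@H](O[Si](C)(C)C(C)(C)C)c2ccc(OC)c(OC)c2)ccc1O[Si](C(C)C)(C(C)C)C(C)C | intermediate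
21 | (3R,4R)-4-[(S)-(3,4-dimethoxyphenyl)(hydroxy)methyl]-3-(4-hydroxy-3-methoxybenzyl)oxolan-2-one | COc1cc(C[C@H]2C(=O)OC[C@@H]2[C@H](O)c2ccc(OC)c(OC)c2)ccc1O | target

Total step count: 14. Longest linear sequence: 12 (steps 1, 2 and 5–14; the branch through steps 3 and 4 is equally long).

Steps most likely to fail

Step 11 (key step). The hydroxyl may add directly to the palladium-activated, electron-rich alkyne (5-endo hydroalkoxylation). Carbonylation may instead run through a palladium hydride that delivers the acyl group to C7 and leads to open-chain esters. The exocyclic double bond may migrate into the ring and erase C8′, or the benzylic silyl ether may be lost to the acid co-catalyst. The fallback sets out from 16. Hydroxyl-directed trans-hydrostannation (Bu3SnH, [Cp*RuCl]4, CH2Cl2, rt) should place tin on C8 and give the (Z)-alkenylstannane F1. Iododestannylation (I2, CH2Cl2, 0 °C) should give the (Z)-alkenyl iodide F2 with retention. Carbonylative lactonisation of this iodide onto the C9′ hydroxyl (Pd(PPh3)4, CO 1 atm, Et3N, MeCN, 60 °C; oxidative addition to zerovalent palladium, CO insertion, acyl capture) should give the (Z)-arylidene lactone F3, the geometric isomer of 18. Reduction of F3 under the conditions of step 12 returns to the route at 19, since the double-bond geometry is lost there.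

Step 8. The aryl-conjugated propargylic mesylate may ionise, or the α-aryl allenylzinc may racemise, eroding the configuration at C8′; facial discrimination of the aromatic aldehyde (anti versus syn) may also be modest. The fallback sets out from 6 and 12 and uses the better-precedented silyl-capped allenylzinc, the aryl group arriving only after both stereocentres are set. (Trimethylsilyl)acetylene is lithiated (n-BuLi, THF, −78 °C) and acylated with 6 to give the alkynyl ketone F4. Transfer hydrogenation as in step 6 gives the (S)-carbinol F5, and mesylation as in step 7 gives the mesylate F6. Addition to 12 under the conditions of step 8 should give the anti C-silyl alkyne F7. K2CO3 in MeOH removes the alkynyl silicon to give the terminal alkyne F8. Sonogashira coupling (PdCl2(PPh3)2, CuI, Et3N, THF, rt) with the aryl iodide F9, made from purchased 4-iodo-2-methoxyphenol and TIPSCl/imidazole, returns to the route at 14.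

Step 10. Discrimination between the primary and the secondary alkyl silyl ether may be incomplete, or silicon may migrate from the C7′ oxygen to the freed C9′ oxygen, which would expose the C7′ hydroxyl to the carbonylation. The fallback sets out from 14 and differentiates the two oxygens with an ester instead. HF·pyridine/pyridine in THF removes the only alkyl silyl ether to give the diol F10. PivCl and pyridine in CH2Cl2 at 0 °C should acylate the primary hydroxyl selectively to give the pivalate F11. TBSOTf and 2,6-lutidine give the silyl ether F12. DIBAL-H in CH2Cl2 at −78 °C removes the pivalate and returns to the route at 16.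

Further compounds
F1 | step 11 | (Z)-alkenylstannane, Bu3Sn on C8 cis to the aryl group, from 16 | OC[C@@H](/C(=C/c1ccc(O[Si](C(C)C)(C(C)C)C(C)C)c(OC)c1)[Sn](CCCC)(CCCC)CCCC)[C@H](O[Si](C)(C)C(C)(C)C)c1ccc(OC)c(OC)c1
F2 | step 11 | (Z)-alkenyl iodide, iodine on C8 cis to the aryl group | OC[C@@H](/C(I)=C/c1ccc(O[Si](C(C)C)(C(C)C)C(C)C)c(OC)c1)[C@H](O[Si](C)(C)C(C)(C)C)c1ccc(OC)c(OC)c1
F3 | step 11 | (3Z,4R)-4-[(S)-(tert-butyldimethylsilyloxy)(3,4-dimethoxyphenyl)methyl]-3-[3-methoxy-4-(triisopropylsilyloxy)benzylidene]oxolan-2-one | O=C1OC[C@H]([C@H](O[Si](C)(C)C(C)(C)C)c2ccc(OC)c(OC)c2)/C1=C/c1ccc(O[Si](C(C)C)(C(C)C)C(C)C)c(OC)c1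
F4 | step 8 | 1-(tert-butyldimethylsilyloxy)-4-(trimethylsilyl)but-3-yn-2-one | C[Si](C)(C)C#CC(=O)CO[Si](C)(C)C(C)(C)C
F5 | step 8 | (S)-1-(tert-butyldimethylsilyloxy)-4-(trimethylsilyl)but-3-yn-2-ol | C[Si](C)(C)C#C[C@H](O)CO[Si](C)(C)C(C)(C)C
F6 | step 8 | (S)-1-(tert-butyldimethylsilyloxy)-4-(trimethylsilyl)but-3-yn-2-yl methanesulfonate | C[Si](C)(C)C#C[C@H](OS(C)(=O)=O)CO[Si](C)(C)C(C)(C)C
F7 | step 8 | (1S,2R)-2-[(tert-butyldimethylsilyloxy)methyl]-1-(3,4-dimethoxyphenyl)-4-(trimethylsilyl)but-3-yn-1-ol | CC(C)(C)[Si](C)(C)OC[C@@H](C#C[Si](C)(C)C)[C@H](O)c1ccc(OC)c(OC)c1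
F8 | step 8 | (1S,2R)-2-[(tert-butyldimethylsilyloxy)methyl]-1-(3,4-dimethoxyphenyl)but-3-yn-1-ol | CC(C)(C)[Si](C)(C)OC[C@@H](C#C)[C@H](O)c1ccc(OC)c(OC)c1
F9 | step 8 | 4-iodo-2-methoxy-1-(triisopropylsilyloxy)benzene | COc1cc(I)ccc1O[Si](C(C)C)(C(C)C)C(C)C
F10 | step 10 | (1S,2R)-1-(3,4-dimethoxyphenyl)-2-{[3-methoxy-4-(triisopropylsilyloxy)phenyl]ethynyl}propane-1,3-diol | OC[C@@H](C#Cc1ccc(O[Si](C(C)C)(C(C)C)C(C)C)c(OC)c1)[C@H](O)c1ccc(OC)c(OC)c1
F11 | step 10 | primary pivalate of F10 | CC(C)(C)C(=O)OC[C@@H](C#Cc1ccc(O[Si](C(C)C)(C(C)C)C(C)C)c(OC)c1)[C@H](O)c1ccc(OC)c(OC)c1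
F12 | step 10 | C7′ TBS ether of F11 | CC(C)(C)C(=O)OC[C@@H](C#Cc1ccc(O[Si](C(C)C)(C(C)C)C(C)C)c(OC)c1)[C@H](O[Si](C)(C)C(C)(C)C)c1ccc(OC)c(OC)c1
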